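**Retrosynthetic overview**
1. Target 31 ⇐ diyne 30 (both ring Z-enoates are carried as ynoates and unveiled last by Lindlar reduction) ⇐ 29 (global PMB removal).
2. C2B–C2A bond: Michael addition of bicyclic β-keto ester 28 to the open-chain enedione 26 (unit A).
3. Cyclopentanone (the last ring formed): squaramide-catalysed Michael/aldol [3+2] of macrocyclic 3,4-dioxo ester 17 with macrocyclic enedione 14 (bonds C2B–C2D and C3D–C4B); rings B and D are made first, both as macrodiolide 14.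
4. 17 ⇐ 14 (1,4-reduction/α-hydroxylation, then oxidation); 14 and 26 ⇐ furan esters 9 and 22 (furan = masked (E)-4-oxo-2-enoic acid; Yamaguchi lactonisation for 14).
5. Stereocentres: C4′/C5′ by Shi epoxidation plus anti opening with PMBOH (enynoate 3, sorbate 18); C7 by enzymatic ketone reduction (7).

Assumption: the ring enoates are Z and the side-chain enoate E, exactly as the SMILES is written.
Labels: unit A = open chain, ring B = macrolide bridging the cyclopentanone, ring D = macrolide fused to it; in each unit C1–C8 are the 7-oxy-4-oxooctanoate carbons and C1′–C6′ the 4,5-dioxyhexenoate carbons. PMB = (4-methoxyphenyl)methyl. SQ-Q = quinine-derived squaramide 3-{[3,5-bis(trifluoromethyl)phenyl]amino}-4-{[(9S)-6′-methoxycinchonan-9-yl]amino}cyclobut-3-ene-1,2-dione; SQ-QD = its quinidine-derived pseudo-enantiomer.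

**Step 1**
Reactants: 1 ethyl prop-2-ynoate; 2 (E)-1-bromoprop-1-ene
Product: 3 ethyl (E)-hex-4-en-2-ynoate
Conditions: PdCl2(PPh3)2 (2 mol%), CuI (4 mol%), K2CO3, THF, 40 °C
Reagents that add atoms: none
Why: Sonogashira coupling of the terminal alkyne with the vinyl bromide retains the E geometry, and the carbonate base avoids amine addition to the propiolate.

**Step 2**
Reactants: 3 ethyl (E)-hex-4-en-2-ynoate
Product: 4 ethyl 3-[(2S,3S)-3-methyloxiran-2-yl]prop-2-ynoate
Conditions: ent-Shi ketone (1,2:4,5-di-O-isopropylidene-β-L-erythro-2,3-hexodiulo-2,6-pyranose, 30 mol%), KHSO5 (as 2KHSO5·KHSO4·K2SO4), K2CO3, Bu4NHSO4 (cat.), MeCN–dimethoxymethane–aq. Na2B4O7 buffer pH 10.5, 0 °C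
Reagents that add atoms: potassium peroxymonosulfate, [K+].[O-]S(=O)(=O)OO
Why: Shi epoxidation: the chiral dioxirane attacks the only alkene through the spiro transition state and gives the trans (S,S) epoxide, which sets C5′ (S) by catalyst control as the first stereocentre of the route.

**Step 3**
Reactants: 4 ethyl 3-[(2S,3S)-3-methyloxiran-2-yl]prop-2-ynoate
Product: 5 ethyl (4R,5S)-5-hydroxy-4-[(4-methoxyphenyl)methoxy]hex-2-ynoate
Conditions: 4-MeOC6H4CH2OH (3 equiv), BF3·OEt2 (10 mol%), CH2Cl2, −40 → −20 °C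
Reagents that add atoms: 4-methoxybenzyl alcohol, COc1ccc(CO)cc1
Why: Lewis-acid-catalysed epoxide alcoholysis by SN2-type attack at the activated propargylic carbon inverts C4′ to R, installs the PMB ether in the same step and leaves the C5′ hydroxyl (S) free.

**Step 4**
Reactants: 5 ethyl (4R,5S)-5-hydroxy-4-[(4-methoxyphenyl)methoxy]hex-2-ynoate
Product: 6 (4R,5S)-5-hydroxy-4-[(4-methoxyphenyl)methoxy]hex-2-ynoic acid
Conditions: LiOH, THF–H2O, 0 °C; then 1 M HCl to pH 3
Reagents that add atoms: lithium hydroxide, [Li+].[OH-]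
Why: Saponification of the ethyl ynoate is fast at 0 °C and touches neither the ether nor the stereocentres.

**Step 5**
Reactants: 7 4-(furan-2-yl)butan-2-one
Product: 8 (2S)-4-(furan-2-yl)butan-2-ol
Conditions: ADH-A (Rhodococcus ruber alcohol dehydrogenase), NAD+ (cat.), i-PrOH (10% v/v), phosphate buffer pH 7.5, 30 °C
Reagents that add atoms: none
Why: Enzymatic asymmetric transfer hydrogenation with Prelog selectivity delivers hydride to the Re face of the methyl ketone and gives the S carbinol (C7).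

**Step 6**
Reactants: 6 (4R,5S)-5-hydroxy-4-[(4-methoxyphenyl)methoxy]hex-2-ynoic acid; 8 (2S)-4-(furan-2-yl)butan-2-ol
Product: 9 (2S)-4-(furan-2-yl)butan-2-yl (4R,5S)-5-hydroxy-4-[(4-methoxyphenyl)methoxy]hex-2-ynoate
Conditions: EDC·HCl, DMAP (10 mol%), 8 (2 equiv), CH2Cl2, −20 → 0 °C, slow addition of 6
Reagents that add atoms: none
Why: Steglich-type esterification in which the unhindered carbinol of 8 (in excess) outcompetes the branched, inductively deactivated C5′ hydroxyl of 6, while the linear alkyne rules out lactonisation.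

**Step 7**
Reactants: 9 (2S)-4-(furan-2-yl)butan-2-yl (4R,5S)-5-hydroxy-4-[(4-methoxyphenyl)methoxy]hex-2-ynoate
Product: 12 (2E,7S)-7-{[(4R,5S)-5-hydroxy-4-[(4-methoxyphenyl)methoxy]hex-2-ynoyl]oxy}-4-oxooct-2-enoic acid, via Z-keto-enal 10 (not isolated), via E-keto-enal 11 (not isolated)
Conditions: NBS, NaHCO3, acetone–H2O, −15 °C; pyridine, rt; then NaClO2, NaH2PO4, 2-methylbut-2-ene, t-BuOH–H2O, 0 °C
Reagents that add atoms: water, O; sodium chlorite, [Na+].[O-]Cl=O
Why: Oxidative furan ring opening (bromination/hydration to the cis keto-enal, base-mediated cis→trans isomerisation) followed by Pinnick oxidation is the standard unmasking of a 2-alkylfuran to an (E)-4-oxo-2-enoic acid and leaves alkyne, PMB ether and alcohol untouched.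

**Step 8**
Reactants: 12 (2E,7S)-7-{[(4R,5S)-5-hydroxy-4-[(4-methoxyphenyl)methoxy]hex-2-ynoyl]oxy}-4-oxooct-2-enoic acid
Product: 14 (3E,8S,13R,14S)-13-[(4-methoxyphenyl)methoxy]-8,14-dimethyl-1,9-dioxacyclotetradec-3-en-11-yne-2,5,10-trione, via mixed anhydride 13 (not isolated)
Conditions: 2,4,6-Cl3C6H2COCl, Et3N, THF, rt; then slow addition to DMAP, toluene (2 mM), 40 °C
Reagents that add atoms: none
Why: Yamaguchi macrolactonisation under high dilution closes the 14-membered diolide through the only free hydroxyl (C5′) without touching a stereocentre.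

**Step 9**
Reactants: 14 enedione macrodiolide (3E,8S,13R,14S)-13-[(4-methoxyphenyl)methoxy]-8,14-dimethyl-1,9-dioxacyclotetradec-3-en-11-yne-2,5,10-trione
Product: 16 (8S,13R,14S)-4-hydroxy-13-[(4-methoxyphenyl)methoxy]-8,14-dimethyl-1,9-dioxacyclotetradec-11-yne-2,5,10-trione (C4 epimers), via lithium enolate 15 (not isolated)
Conditions: Li[HB(s-Bu)3] (1.05 equiv), THF, −78 °C; then 2-(phenylsulfonyl)-3-phenyloxaziridine, −78 °C; aq. NH4Cl
Reagents that add atoms: 2-(phenylsulfonyl)-3-phenyloxaziridine, O=S(=O)(N1OC1c1ccccc1)c1ccccc1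
Why: Conjugate hydride addition to the doubly activated alkene gives regiospecifically the ketone enolate, and Davis oxidation hydroxylates it at the carbon β to the ester (configuration irrelevant, it becomes a ketone).

**Step 10**
Reactants: 16 (8S,13R,14S)-4-hydroxy-13-[(4-methoxyphenyl)methoxy]-8,14-dimethyl-1,9-dioxacyclotetradec-11-yne-2,5,10-trione
Product: 17 (8S,13R,14S)-13-[(4-methoxyphenyl)methoxy]-8,14-dimethyl-1,9-dioxacyclotetradec-11-yne-2,4,5,10-tetrone (largely enolised; used crude)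
Conditions: Dess–Martin periodinane, NaHCO3, CH2Cl2, 0 °C → rt
Reagents that add atoms: none
Why: Dess–Martin oxidation of the α-hydroxy ketone gives the 1,2-diketone, which is at the same time a β-keto ester (C2B nucleophile, C4B electrophile).

**Step 11**
Reactants: 18 ethyl (2E,4E)-hexa-2,4-dienoate
Product: 19 ethyl (2E)-3-[(2S,3S)-3-methyloxiran-2-yl]prop-2-enoate
Conditions: ent-Shi ketone (30 mol%), KHSO5 (as 2KHSO5·KHSO4·K2SO4), K2CO3, Bu4NHSO4 (cat.), MeCN–dimethoxymethane–aq. Na2B4O7 buffer pH 10.5, 0 °C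
Reagents that add atoms: potassium peroxymonosulfate, [K+].[O-]S(=O)(=O)OO
Why: Shi epoxidation is selective for the electron-richer distal alkene of the dienoate and gives the (S,S) epoxide by the same catalyst control as in step 2.

**Step 12**
Reactants: 19 ethyl (2E)-3-[(2S,3S)-3-methyloxiran-2-yl]prop-2-enoate
Product: 20 ethyl (2E,4R,5S)-5-hydroxy-4-[(4-methoxyphenyl)methoxy]hex-2-enoate
Conditions: 4-MeOC6H4CH2OH (3 equiv), BF3·OEt2 (10 mol%), CH2Cl2, −40 → −20 °C
Reagents that add atoms: 4-methoxybenzyl alcohol, COc1ccc(CO)cc1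
Why: Lewis-acid-catalysed alcoholysis of the γ,δ-epoxy enoate at the allylic γ-carbon with inversion gives the anti (4R,5S) pattern.

**Step 13**
Reactants: 20 ethyl (2E,4R,5S)-5-hydroxy-4-[(4-methoxyphenyl)methoxy]hex-2-enoate
Product: 21 (2E,4R,5S)-5-hydroxy-4-[(4-methoxyphenyl)methoxy]hex-2-enoic acid
Conditions: LiOH, THF–H2O, 0 °C; then 1 M HCl to pH 3
Reagents that add atoms: lithium hydroxide, [Li+].[OH-]
Why: Simple saponification; the E-enoate cannot lactonise onto either oxygen.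

**Step 14**
Reactants: 21 (2E,4R,5S)-5-hydroxy-4-[(4-methoxyphenyl)methoxy]hex-2-enoic acid; 8 (2S)-4-(furan-2-yl)butan-2-ol
Product: 22 (2S)-4-(furan-2-yl)butan-2-yl (2E,4R,5S)-5-hydroxy-4-[(4-methoxyphenyl)methoxy]hex-2-enoate
Conditions: EDC·HCl, DMAP (10 mol%), 8 (2 equiv), CH2Cl2, −20 → 0 °C, slow addition of 21
Reagents that add atoms: none
Why: Steglich-type esterification, chemoselective for the unhindered carbinol of 8 as in step 6.

**Step 15**
Reactants: 22 (2S)-4-(furan-2-yl)butan-2-yl (2E,4R,5S)-5-hydroxy-4-[(4-methoxyphenyl)methoxy]hex-2-enoate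
Product: 25 (2E,7S)-7-{[(2E,4R,5S)-5-hydroxy-4-[(4-methoxyphenyl)methoxy]hex-2-enoyl]oxy}-4-oxooct-2-enoic acid, via Z-keto-enal 23 (not isolated), via E-keto-enal 24 (not isolated)
Conditions: NBS, NaHCO3, acetone–H2O, −15 °C; pyridine, rt; then NaClO2, NaH2PO4, 2-methylbut-2-ene, t-BuOH–H2O, 0 °C
Reagents that add atoms: water, O; sodium chlorite, [Na+].[O-]Cl=O
Why: Same furan-to-(E)-4-oxo-2-enoic acid unmasking as step 7; the furan reacts with NBS far faster than the electron-poor enoate.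

**Step 16**
Reactants: 25 (2E,7S)-7-{[(2E,4R,5S)-5-hydroxy-4-[(4-methoxyphenyl)methoxy]hex-2-enoyl]oxy}-4-oxooct-2-enoic acid
Product: 26 (4-methoxyphenyl)methyl (2E,7S)-7-{[(2E,4R,5S)-5-hydroxy-4-[(4-methoxyphenyl)methoxy]hex-2-enoyl]oxy}-4-oxooct-2-enoate
Conditions: 4-MeOC6H4CH2Cl, KHCO3, Bu4NI (cat.), DMF, rt
Reagents that add atoms: 4-methoxybenzyl chloride, COc1ccc(CCl)cc1
Why: Carboxylate O-alkylation gives the PMB ester, which restores full Michael reactivity of the enedione and is cleaved later together with the PMB ethers.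

**Step 17**
Reactants: 17 macrocyclic 3,4-dioxo ester (8S,13R,14S)-13-[(4-methoxyphenyl)methoxy]-8,14-dimethyl-1,9-dioxacyclotetradec-11-yne-2,4,5,10-tetrone; 14 enedione macrodiolide
Product: 28 bis-macrocyclic cyclopentanone (ring C2B–C3B(=O)–C4B(OH)–C3D–C2D; 2B-S 4B-S 3D-S 2D-S; C2B–H; ring B bridging C2B/C4B cis; ring D trans-fused at C2D/C3D; both rings as ynoates with 4′-OPMB), via Michael adduct 27 (not isolated)
Conditions: SQ-QD or SQ-Q (10 mol%, the pseudo-enantiomer giving the 2D-S adduct), CH2Cl2 (0.1 M), 4 Å MS, −20 °C → rt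
Reagents that add atoms: none
Why: Proposed new method: a bifunctional amine–squaramide-catalysed formal [3+2] Michael/aldol annulation between two 14-membered rings, in which the quinuclidine deprotonates the enolised 3,4-dioxo ester 17 at C2B while the squaramide N–H pair binds the ketone/ester of enedione 14, so that the ion-paired enolate adds to C2D (β to the ketone, Re face, sets C2D = S) and the resulting C3D ketone enolate closes 5-exo onto the adjacent C4B ketone of the 1,2-dione through the hydrogen-bonded arrangement that puts 4B-OH cis to the C4D acyl group and ring D trans-fused (sets C3D = S, C4B = S), with C2B equilibrating to the only epimer that lets ring B bridge cis; transannular attack on the ynoate is disfavoured because it would need the s-cis ester rotamer; the closest known reactions are amine–thiourea/squaramide Michael/aldol and Michael/Henry [3+2] cyclopentannulations of 1,2-diones with nitroalkenes or enals and Michael additions of β-keto esters to 4-oxo-2-enoates, none shown with an enedione as the two-carbon partner or with macrocyclic partners.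

**Step 18**
Reactants: 28 bis-macrocyclic cyclopentanone; 26 PMB ester enedione (unit A)
Product: 29 protected trimer (28 carrying at C2B the 2A-R side chain CH(CO2PMB)CH2C(=O)CH2CH2CH(CH3)OC(=O)–(E)-CH=CH–CH(OPMB)–CH(OH)CH3; C2B = S)
Conditions: SQ-QD (20 mol%), toluene (0.5 M), rt
Reagents that add atoms: none
Why: Organocatalytic Michael addition of a β-keto ester to a 4-oxo-2-enoate at C2A (β to the ketone); the enolate of 28 can only be attacked anti to the ring B bridge (sets quaternary C2B = S) and the catalyst steers it to the Si face of C2A (sets C2A = R).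

**Step 19**
Reactants: 29 protected trimer
Product: 30 diyne trimer acid (target skeleton with C2′≡C3′ in rings B and D; all hydroxyls and the carboxylic acid free)
Conditions: CF3CO2H–CH2Cl2 (1:4), anisole, 0 °C
Reagents that add atoms: none
Why: Acidolysis removes the three PMB ethers and the PMB ester as the stabilised benzylic cation (trapped by anisole) at a stage where the freed 4′-hydroxyls sit next to alkynes and cannot lactonise.

**Step 20**
Reactants: 30 diyne trimer acid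
Product: 31 CNP0078817.1 (target)
Conditions: H2 (1 atm), Pd/CaCO3 poisoned with Pb(OAc)2, quinoline, EtOAc, 0 °C, stopped after 2 equiv H2; cold neutral work-up
Reagents that add atoms: none
Why: Lindlar semi-hydrogenation adds H2 syn to both ynoates and gives the two Z ring enoates under neutral conditions, while the E enoate and the ketones are not reduced and the lactonisation-prone Z-γ-hydroxy enoates appear only in the last step.

**Compound list**
1 | ethyl prop-2-ynoate | C#CC(=O)OCC | starting material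
2 | (E)-1-bromoprop-1-ene | C/C=C/Br | starting material
3 | ethyl (E)-hex-4-en-2-ynoate | C/C=C/C#CC(=O)OCC | intermediate
4 | ethyl 3-[(2S,3S)-3-methyloxiran-2-yl]prop-2-ynoate | C[C@@H]1O[C@H]1C#CC(=O)OCC | intermediate
5 | ethyl (4R,5S)-5-hydroxy-4-[(4-methoxyphenyl)methoxy]hex-2-ynoate | C[C@H](O)[C@H](OCc1ccc(OC)cc1)C#CC(=O)OCC | intermediate
6 | (4R,5S)-5-hydroxy-4-[(4-methoxyphenyl)methoxy]hex-2-ynoic acid | C[C@H](O)[C@H](OCc1ccc(OC)cc1)C#CC(=O)O | intermediate
7 | 4-(furan-2-yl)butan-2-one | CC(=O)CCc1ccco1 | starting material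
8 | (2S)-4-(furan-2-yl)butan-2-ol | C[C@H](O)CCc1ccco1 | intermediate
9 | (2S)-4-(furan-2-yl)butan-2-yl (4R,5S)-5-hydroxy-4-[(4-methoxyphenyl)methoxy]hex-2-ynoate | C[C@H](O)[C@H](OCc1ccc(OC)cc1)C#CC(=O)O[C@@H](C)CCc1ccco1 | intermediate
10 | Z-keto-enal: (2S,6Z)-5,8-dioxooct-6-en-2-yl (4R,5S)-5-hydroxy-4-[(4-methoxyphenyl)methoxy]hex-2-ynoate | C[C@H](O)[C@H](OCc1ccc(OC)cc1)C#CC(=O)O[C@@H](C)CCC(=O)/C=C\C=O | intermediate
11 | E-keto-enal: (2S,6E)-5,8-dioxooct-6-en-2-yl (4R,5S)-5-hydroxy-4-[(4-methoxyphenyl)methoxy]hex-2-ynoate | C[C@H](O)[C@H](OCc1ccc(OC)cc1)C#CC(=O)O[C@@H](C)CCC(=O)/C=C/C=O | intermediate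
12 | (2E,7S)-7-{[(4R,5S)-5-hydroxy-4-[(4-methoxyphenyl)methoxy]hex-2-ynoyl]oxy}-4-oxooct-2-enoic acid | C[C@H](O)[C@H](OCc1ccc(OC)cc1)C#CC(=O)O[C@@H](C)CCC(=O)/C=C/C(=O)O | intermediate
13 | mixed anhydride of 12 with 2,4,6-trichlorobenzoic acid | C[C@H](O)[C@H](OCc1ccc(OC)cc1)C#CC(=O)O[C@@H](C)CCC(=O)/C=C/C(=O)OC(=O)c1c(Cl)cc(Cl)cc1Cl | intermediate
14 | (3E,8S,13R,14S)-13-[(4-methoxyphenyl)methoxy]-8,14-dimethyl-1,9-dioxacyclotetradec-3-en-11-yne-2,5,10-trione | C[C@@H]1OC(=O)/C=C/C(=O)CC[C@H](C)OC(=O)C#C[C@H]1OCc2ccc(OC)cc2 | intermediate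
15 | lithium enolate of the 3,4-dihydro form of 14 (C4=C5 enolate, geometry not defined) | [Li+].C[C@@H]1OC(=O)CC=C([O-])CC[C@H](C)OC(=O)C#C[C@H]1OCc2ccc(OC)cc2 | intermediate
16 | (8S,13R,14S)-4-hydroxy-13-[(4-methoxyphenyl)methoxy]-8,14-dimethyl-1,9-dioxacyclotetradec-11-yne-2,5,10-trione (C4 epimers) | C[C@@H]1OC(=O)CC(O)C(=O)CC[C@H](C)OC(=O)C#C[C@H]1OCc2ccc(OC)cc2 | intermediate
17 | (8S,13R,14S)-13-[(4-methoxyphenyl)methoxy]-8,14-dimethyl-1,9-dioxacyclotetradec-11-yne-2,4,5,10-tetrone | C[C@@H]1OC(=O)CC(=O)C(=O)CC[C@H](C)OC(=O)C#C[C@H]1OCc2ccc(OC)cc2 | intermediate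
18 | ethyl (2E,4E)-hexa-2,4-dienoate | C/C=C/C=C/C(=O)OCC | starting material
19 | ethyl (2E)-3-[(2S,3S)-3-methyloxiran-2-yl]prop-2-enoate | C[C@@H]1O[C@H]1/C=C/C(=O)OCC | intermediate
20 | ethyl (2E,4R,5S)-5-hydroxy-4-[(4-methoxyphenyl)methoxy]hex-2-enoate | C[C@H](O)[C@H](OCc1ccc(OC)cc1)/C=C/C(=O)OCC | intermediate
21 | (2E,4R,5S)-5-hydroxy-4-[(4-methoxyphenyl)methoxy]hex-2-enoic acid | C[C@H](O)[C@H](OCc1ccc(OC)cc1)/C=C/C(=O)O | intermediate
22 | (2S)-4-(furan-2-yl)butan-2-yl (2E,4R,5S)-5-hydroxy-4-[(4-methoxyphenyl)methoxy]hex-2-enoate | C[C@H](O)[C@H](OCc1ccc(OC)cc1)/C=C/C(=O)O[C@@H](C)CCc1ccco1 | intermediate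
23 | Z-keto-enal: (2S,6Z)-5,8-dioxooct-6-en-2-yl (2E,4R,5S)-5-hydroxy-4-[(4-methoxyphenyl)methoxy]hex-2-enoate | C[C@H](O)[C@H](OCc1ccc(OC)cc1)/C=C/C(=O)O[C@@H](C)CCC(=O)/C=C\C=O | intermediate
24 | E-keto-enal: (2S,6E)-5,8-dioxooct-6-en-2-yl (2E,4R,5S)-5-hydroxy-4-[(4-methoxyphenyl)methoxy]hex-2-enoate | C[C@H](O)[C@H](OCc1ccc(OC)cc1)/C=C/C(=O)O[C@@H](C)CCC(=O)/C=C/C=O | intermediate
25 | (2E,7S)-7-{[(2E,4R,5S)-5-hydroxy-4-[(4-methoxyphenyl)methoxy]hex-2-enoyl]oxy}-4-oxooct-2-enoic acid | C[C@H](O)[C@H](OCc1ccc(OC)cc1)/C=C/C(=O)O[C@@H](C)CCC(=O)/C=C/C(=O)O | intermediate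
26 | (4-methoxyphenyl)methyl (2E,7S)-7-{[(2E,4R,5S)-5-hydroxy-4-[(4-methoxyphenyl)methoxy]hex-2-enoyl]oxy}-4-oxooct-2-enoate | C[C@H](O)[C@H](OCc1ccc(OC)cc1)/C=C/C(=O)O[C@@H](C)CCC(=O)/C=C/C(=O)OCc1ccc(OC)cc1 | intermediate
27 | open Michael adduct: tetrone 17 bonded through C2B (epimers) to C2D (S) of the 2,3-dihydro form of 14 | O=C1O[C@@H](C)[C@H](OCc2ccc(OC)cc2)C#CC(=O)O[C@@H](C)CCC(=O)C(=O)C1[C@@H]1CC(=O)CC[C@H](C)OC(=O)C#C[C@@H](OCc2ccc(OC)cc2)[C@H](C)OC1=O | intermediate
28 | bis-macrocyclic cyclopentanone (2B-S,4B-S,3D-S,2D-S; C2B–H; rings B and D as 4′-OPMB ynoate diolides) | [C@@H]12C(=O)O[C@@H](C)[C@H](OCc3ccc(OC)cc3)C#CC(=O)O[C@@H](C)CC[C@@](O)(C1=O)[C@H]1C(=O)CC[C@H](C)OC(=O)C#C[C@@H](OCc3ccc(OC)cc3)[C@H](C)OC(=O)[C@@H]12 | intermediate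
29 | protected trimer (28 with the 2A-R unit A side chain at quaternary C2B; three PMB ethers, one PMB ester, 5′A-OH free) | C[C@H](O)[C@H](OCc1ccc(OC)cc1)/C=C/C(=O)O[C@@H](C)CCC(=O)C[C@@H](C(=O)OCc1ccc(OC)cc1)[C@@]12C(=O)O[C@@H](C)[C@H](OCc3ccc(OC)cc3)C#CC(=O)O[C@@H](C)CC[C@@](O)(C1=O)[C@H]1C(=O)CC[C@H](C)OC(=O)C#C[C@@H](OCc3ccc(OC)cc3)[C@H](C)OC(=O)[C@@H]12 | intermediate
30 | diyne trimer acid (target with C2′≡C3′ in rings B and D) | C[C@H](O)[C@H](O)/C=C/C(=O)O[C@@H](C)CCC(=O)C[C@@H](C(=O)O)[C@@]12C(=O)O[C@@H](C)[C@H](O)C#CC(=O)O[C@@H](C)CC[C@@](O)(C1=O)[C@H]1C(=O)CC[C@H](C)OC(=O)C#C[C@@H](O)[C@H](C)OC(=O)[C@@H]12 | intermediate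
31 | CNP0078817.1 | C[C@H](O)[C@H](O)/C=C/C(=O)O[C@@H](C)CCC(=O)C[C@@H](C(=O)O)[C@@]12C(=O)O[C@@H](C)[C@H](O)/C=C\C(=O)O[C@@H](C)CC[C@@](O)(C1=O)[C@H]1C(=O)CC[C@H](C)OC(=O)/C=C\[C@@H](O)[C@H](C)OC(=O)[C@@H]12 | target

**Totals**
Total step count: 20. Longest linear sequence: 13 steps (1–4, 6–10, 17–20).

**Three steps most likely to fail**

Step 17 (the proposed new annulation). The risks are low face selectivity at C2D, a mismatched aldol and self-condensation of 17. The fallback uses known Mukaiyama and magnesium-enolate chemistry under substrate control. It sets out from 17, which is silylated with Me3SiOTf/Et3N to the silyl enol ether (3Z,8S,13R,14S)-13-[(4-methoxyphenyl)methoxy]-8,14-dimethyl-4-[(trimethylsilyl)oxy]-1,9-dioxacyclotetradec-3-en-11-yne-2,5,10-trione F1. A Sc(OTf)3-catalysed Mukaiyama–Michael addition of F1 to 14 gives, after aqueous work-up, the open adduct 27, now isolated and separated from its C2D epimer. Soft enolisation of 27 with MgBr2·OEt2/i-Pr2NEt then closes the chelated intramolecular aldol, and the fallback comes back to the route at 28.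

Step 18 (Michael addition creating the quaternary C2B next to tertiary C2A). The tertiary, bridged enolate of 28 may be too hindered. The fallback inverts the order of the two C–C bond formations and sets out from 17 and 26. SQ-QD-catalysed Michael addition of the unhindered secondary enolate of 17 to 26 gives the 2B-substituted tetrone F2 (17 carrying the 2A-R unit A side chain at C2B), which fixes C2A first. F2 is then subjected to the step-17 annulation with 14 (whichever of SQ-QD or SQ-Q delivers 2D-S, CH2Cl2): the Michael addition now forms the quaternary centre inside the cascade, giving the open adduct F3 (not isolated), whose aldol closure comes back to the route at 29.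

Step 3 (regio- and stereospecific opening of the electron-poor epoxy ynoate). Attack at C5′ would give the enantiomeric anti series, and PMBOH can self-condense. The fallback sets out from 2 and builds the carboxyl group last. Sonogashira coupling of 2 with ethynyltrimethylsilane (PdCl2(PPh3)2, CuI, i-Pr2NH) gives (E)-trimethyl(pent-3-en-1-yn-1-yl)silane F4. Shi epoxidation with the same ent-ketone gives trimethyl{[(2S,3S)-3-methyloxiran-2-yl]ethynyl}silane F5. BF3·OEt2/PMBOH at −78 °C opens F5 at the propargylic carbon, which the electron-rich silylalkyne now activates unambiguously, to (2S,3R)-3-[(4-methoxyphenyl)methoxy]-5-(trimethylsilyl)pent-4-yn-2-ol F6. K2CO3/MeOH removes silicon to (2S,3R)-3-[(4-methoxyphenyl)methoxy]pent-4-yn-2-ol F7. Double deprotonation with n-BuLi (2.2 equiv) and carboxylation with CO2, then acid work-up, comes back to the route at 6.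

**Further compounds**
F1 | step 17 | (3Z,8S,13R,14S)-13-[(4-methoxyphenyl)methoxy]-8,14-dimethyl-4-[(trimethylsilyl)oxy]-1,9-dioxacyclotetradec-3-en-11-yne-2,5,10-trione | C[C@@H]1OC(=O)/C=C(\O[Si](C)(C)C)C(=O)CC[C@H](C)OC(=O)C#C[C@H]1OCc2ccc(OC)cc2
F2 | step 18 | tetrone 17 carrying at C2B (epimers) the 2A-R unit A side chain of 26 | C[C@H](O)[C@H](OCc1ccc(OC)cc1)/C=C/C(=O)O[C@@H](C)CCC(=O)C[C@@H](C(=O)OCc1ccc(OC)cc1)C1C(=O)O[C@@H](C)[C@H](OCc2ccc(OC)cc2)C#CC(=O)O[C@@H](C)CCC(=O)C1=O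
F3 | step 18 | open Michael adduct of F2 and 14 (quaternary C2B bonded to C2D; C3D as CH2; C4B still a ketone) | C[C@H](O)[C@H](OCc1ccc(OC)cc1)/C=C/C(=O)O[C@@H](C)CCC(=O)C[C@@H](C(=O)OCc1ccc(OC)cc1)[C@]1(C(=O)O[C@@H](C)[C@H](OCc2ccc(OC)cc2)C#CC(=O)O[C@@H](C)CCC(=O)C1=O)[C@@H]1CC(=O)CC[C@H](C)OC(=O)C#C[C@@H](OCc2ccc(OC)cc2)[C@H](C)OC1=O
F4 | step 3 | (E)-trimethyl(pent-3-en-1-yn-1-yl)silane | C/C=C/C#C[Si](C)(C)C
F5 | step 3 | trimethyl{[(2S,3S)-3-methyloxiran-2-yl]ethynyl}silane | C[C@@H]1O[C@H]1C#C[Si](C)(C)C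
F6 | step 3 | (2S,3R)-3-[(4-methoxyphenyl)methoxy]-5-(trimethylsilyl)pent-4-yn-2-ol | C[C@H](O)[C@H](OCc1ccc(OC)cc1)C#C[Si](C)(C)C
F7 | step 3 | (2S,3R)-3-[(4-methoxyphenyl)methoxy]pent-4-yn-2-ol | C[C@H](O)[C@H](OCc1ccc(OC)cc1)C#C
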